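## The problem

Compound 23 is a linear tridepside. Three 2,4-dioxygenated 6-methylbenzoyl rings are joined by two aryl ester links, one from O4 of ring A to the carboxyl carbon of ring B and one from O4 of ring B to the carboxyl carbon of ring C; ring A ends in a methyl ester. There is no stereocentre, so the task is oxygen differentiation and ester chemoselectivity, not stereocontrol. The six phenolic oxygens occur in three states: methoxy at C2 of rings A and B, acyloxy at C4 of rings A and B, and free hydroxyl at C2 and C4 of ring C. On every ring the chelated ortho oxygen therefore has to be told from the para oxygen. The two depside esters and the methyl ester are the fragile groups. Aryl esters are cleaved or scrambled by hydroxide, alkoxide, amines and free phenoxides, rearrange under ultraviolet light, and do not survive the Lewis acids that cleave methyl ethers, so the last deprotection must be neutral. Each acyl carbon is flanked by a methyl group and an oxygen substituent, which slows both ester formation by acyl transfer and ester hydrolysis. The feature that opens a ring-forming route is the polyketide pattern of ring B: C1 with its carboxyl, C2 with its oxygen and C3 form an acetoacetate chain that can already be esterified to ring A, while C4 with its oxygen, C5 and C6 with its methyl form an acetyl ketene acetal. Ring B can thus be condensed from a 1,3-dinucleophile and a 1,3-dielectrophile around a preformed A–B ester.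

## Retrosynthesis

Target 23 is traced to its ring C dibenzyl ether 22 by cutting the two O–CH2 bonds. Methyl, acyl or silyl protection would need Lewis acid, base or fluoride for removal, and each of these threatens the two aryl esters; benzyl ethers leave under neutral hydrogenolysis. The forward step only has to spare esters.

The ester C–O bond between O4 of ring B and the ring C carbonyl is cut next, giving the A–B phenol 18 and the acid chloride 21. Ring C is the parent orsellinoyl unit and comes from methyl orsellinate 1 by exhaustive benzylation (19), saponification (20) and chlorination (21). Building it by annulation would spend steps on the one ring that can be bought. The cut removes a third of the molecule and leaves a phenol with two free ortho positions. The forward acylation must deliver a di-ortho-substituted acyl group without disturbing the A–B ester.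

Phenol 18 is taken back through its benzyl ether 17 to the salicylate 16 by cutting the O2–CH3 bond of ring B. This order follows from the way ring B is made: 16 is the form in which the ring is born, with O4 benzylated and O2 free and chelated. The two oxygens therefore never have to be differentiated by selective alkylation. The forward steps are O-methylation of a hydrogen-bonded phenol next to an aryl ester, then hydrogenolysis.

Ring B of 16 is cut at C3–C4 and C1–C6 into the 1,3-bis(silyloxy)diene 9, which carries ring A as its ester alkoxy group, and the ketene dibenzyl acetal enone 15. The neighbouring cut, the ester C–O bond between rings A and B, is the classical one and is shorter here, since it would join 4 to an acid made from 3; it is held in reserve as the fallback. Four things speak for the ring cut: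
- the A–B ester is formed at an unhindered acetoacetyl carbon without a coupling reagent;
- the hindered benzoate is created around that ester and never has to undergo acyl transfer;
- O2 and O4 of ring B come out differentiated;
- the C6 substituent of ring B becomes a variable set by the acyl group of the enone.

The other ring cut, C1–C2 and C5–C6, is Alternative 3 below. The precursors are an acyclic four-carbon dinucleophile and a four-carbon dielectrophile. The forward reaction must join the diene terminus to the acetal carbon and the central diene carbon to the ketone, at a temperature low enough for the benzyl groups and the aryl ester to survive the Lewis acid.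

Diene 9 is the double silyl enol ether of the aryl acetoacetate 7. Cutting the two O–Si bonds in turn leads through the mono-silyl enol ether 8 to 7. Cutting the phenol O–acyl bond of 7 gives the ring A phenol 4 and the dioxinone 5, the precursor of acetylketene 6, which is the acylating species. Stepwise silylation is preferred because the first enolisation is easy, while the second, at the methyl group, needs a strong base and is best run on the already neutral enol ether. The forward sequence must never hold a free enolate of the aryl ester at a temperature at which it could expel the ring A aryloxide.

Phenol 4 differs from methyl orsellinate 1 only by the methyl on O2. The para hydroxyl of 1 is the more reactive, so it is blocked first as a benzyl ether (2), the chelated hydroxyl is methylated (3) and the benzyl group is removed. These are three routine steps with no new skeletal bond.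

Enone 15 is cut at its two C–O bonds to 4,4-dichlorobut-3-en-2-one 13 and benzyl alcohol 14. Compound 13 is cut at the bond between its CH and the acetyl carbon to acetyl chloride 10 and 1,1-dichloroethene 11, by way of the trichloro ketone 12. Benzyl is chosen as the acetal alkyl group because it must later leave O4 of ring B under the same neutral conditions that serve at the end; a methyl acetal would place a methyl group on the wrong oxygen.

## Roads not taken

Alternative 1: Ring C would be formed last by a Danheiser benzannulation, cutting ring C bonds C1–C2, C2–C3, C4–C5 and C5–C6. Phenol 18 would be esterified to the diazoketone A2. Its photochemical Wolff rearrangement (making C5–C6) gives a vinylketene, which adds the silyloxyalkyne A3 in a (2+2) step (C2–C3 and C4–C5). Four-electron ring opening and six-electron closure (C1–C2) then deliver A1, the 4-O-triisopropylsilyl ether of 23, which would be desilylated.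
- Merits: the hindered acyl transfer of step 15 is avoided, because the ester of A2 is an unhindered enoate, and ring C is born with both oxygens in place and the chelated one free.
- Weak points: ring C is the only ring that needs no construction, as 21 comes from 1 in three steps. Ultraviolet irradiation of a molecule with two aryl benzoate links invites photo-Fries rearrangement. The vinylketene carries an ester on the carbon that must close the ring, which slows the electrocyclisation of an already electron-poor triene. A2 requires a regioselectively mono-activated methylbutenedioic acid and a diazo homologation, and A3 is a labile ynol ether made separately. The final desilylation puts fluoride next to two aryl esters.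
- Comparison: the step count is no lower (esterification, diazoketone formation, photolysis and desilylation on the main line, against steps 15 and 16 fed by a three-step side branch). The riskiest operation would be the last C–C bond-forming event on the most advanced intermediate, whereas the chosen plan places its risk at step 9 on cheap fragments. The alternative is better in one respect, the absence of a hindered esterification. The chosen plan sets against this a coupling type that is standard for depsides and has an acid-mediated reserve.

Alternative 2: Ring A would be made from a 2-pyrone, cutting ring A bonds C3–C4 and C5–C6. Pyrone A5 and the ketene bis(silyl) acetal A6 would undergo (4+2) cycloaddition. The bridged adduct loses its lactone bridge by decarboxylation and then a silanol, giving A4, which is the same compound as phenol 4.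
- Merits: methoxy at C2 and free hydroxyl at C4 arise directly, with no benzyl detour and no hydrogenation. The polarities match, since the nucleophilic CH2 of A6 meets pyrone C6, which is β to the ester.
- Weak points: the methoxy group at pyrone C4 makes the diene a poorer acceptor, and the methyl on C6 hinders the carbon under attack, so the ketene acetal may stop at conjugate addition or open the lactone. A5 itself needs pyrone construction and O-methylation. Most important, the alternative only remakes the simplest fragment and leaves both ester links and ring B to other chemistry.
- Comparison: about the same number of steps to 4 (three either way), lower certainty, and no contribution to the real difficulty. Its one advantage, differentiation of the ring A oxygens without protecting groups, is matched in the chosen plan by three steps that are each routine.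

Alternative 3: Ring B would be made by Diels–Alder reaction, cutting ring B bonds C1–C2 and C5–C6. Phenol 4 would be esterified to the but-2-ynoate A8 and heated with the ketene acetal diene A9. The adduct aromatises by loss of one methoxy group as the alcohol and of the silyl group, giving A7, which is identical with phenol 18.
- Merits: this is the closest relative of the chosen plan, since ring B is again built around the preformed A–B ester, and it is shorter. A7 carries methoxy at C2 and a free hydroxyl at C4 as the target requires, so steps 5, 6, 10 and 11 fall away and 18 would be reached in about four fewer linear steps. The regiochemistry is inherent (nucleophilic diene terminus to the β-carbon of the ynoate), and cycloadditions of such dienes with β-alkyl alkynoates to 2-alkoxy-4-hydroxy-6-alkylbenzoates are known.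
- Weak points: a but-2-ynoate is a sluggish dienophile, because its methyl group both deactivates and shields the carbon that must accept the diene terminus. The reaction is therefore run hot and long with a large excess of a diene that is thermally and hydrolytically fragile. Under those conditions the aryl ester of A8 is an activated acyl donor toward a silyl ketene acetal, and conjugate addition without ring closure competes.
- Comparison: in step economy this road is better, and if the cycloaddition proved efficient on an aryl but-2-ynoate it would be the method of choice. The chosen plan sets against it a ring formation driven by a Lewis acid at −78 °C instead of heat, in which both C–C bonds form between strongly polarised partners (a silyl enol ether with an activated ketene acetal carbon, then an intramolecular aldol). It also gives an intermediate, 16, whose O2 and O4 can be addressed separately.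

Key step: step 9

Remark: enol ether 8 is expected as an E/Z mixture (its SMILES leaves the double bond undefined), and 9 is drawn as the 1Z isomer that the s-cis enoate conformer of 8 should give; both geometries are erased in steps 6 and 9 and have no bearing on the route.

## Route

Step 1
Reactants: 1 methyl orsellinate (methyl 2,4-dihydroxy-6-methylbenzoate)
Product: 2 methyl 4-(benzyloxy)-2-hydroxy-6-methylbenzoate
Conditions: BnBr (1.05 equiv), K2CO3 (1.2 equiv), acetone, reflux
Reagents that add atoms: benzyl bromide, BrCc1ccccc1
Why: Williamson etherification; the 4-hydroxyl is the more acidic, unchelated phenol, while the 2-hydroxyl is held in a hydrogen bond to the ester carbonyl, so one equivalent of benzyl bromide should stop at the 4-O-benzyl ether.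

Step 2
Reactants: 2 methyl 4-(benzyloxy)-2-hydroxy-6-methylbenzoate
Product: 3 methyl 4-(benzyloxy)-2-methoxy-6-methylbenzoate
Conditions: MeI (3 equiv), K2CO3 (2 equiv), DMF, 50 °C
Reagents that add atoms: iodomethane, CI
Why: Williamson methylation of the remaining chelated phenol, which needs the dipolar solvent and excess iodomethane; the benzyl ether and the hindered methyl ester are inert.

Step 3
Reactants: 3 methyl 4-(benzyloxy)-2-methoxy-6-methylbenzoate
Product: 4 methyl 4-hydroxy-2-methoxy-6-methylbenzoate
Conditions: H2 (1 atm), 10% Pd/C, EtOAc–MeOH, rt
Reagents that add atoms: none
Why: Catalytic hydrogenolysis of the benzyl aryl ether; the methyl ester and the methyl ether are untouched.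

Step 4
Reactants: 4 methyl 4-hydroxy-2-methoxy-6-methylbenzoate; 5 2,2,6-trimethyl-4H-1,3-dioxin-4-one
Product: 7 3-methoxy-4-(methoxycarbonyl)-5-methylphenyl 3-oxobutanoate, via acetylketene 6 (not isolated)
Conditions: 5 (1.5 equiv), xylene, 140 °C, acetone distilled off
Reagents that add atoms: none
Why: Retro-(4+2) thermolysis of the dioxinone releases acetylketene, which adds the phenol O–H to give the aryl acetoacetate; the A–B ester oxygen–carbon bond is thus made at an unhindered acyl carbon without base or coupling reagent.

Step 5
Reactants: 7 3-methoxy-4-(methoxycarbonyl)-5-methylphenyl 3-oxobutanoate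
Product: 8 3-methoxy-4-(methoxycarbonyl)-5-methylphenyl 3-(trimethylsilyloxy)but-2-enoate (E/Z mixture)
Conditions: Me3SiOTf (1.1 equiv), Et3N (1.3 equiv), Et2O, 0 °C; decant from the ammonium salt, concentrate
Reagents that add atoms: trimethylsilyl trifluoromethanesulfonate, C[Si](C)(C)OS(=O)(=O)C(F)(F)F
Why: Soft enolisation of the β-keto ester: the silyl triflate activates the ketone oxygen and the amine removes the α-proton, so the silyl enol ether forms quickly at 0 °C and no free enolate accumulates that could expel the ring A aryloxide.

Step 6
Reactants: 8 3-methoxy-4-(methoxycarbonyl)-5-methylphenyl 3-(trimethylsilyloxy)but-2-enoate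
Product: 9 (1Z)-1-[3-methoxy-4-(methoxycarbonyl)-5-methylphenoxy]-1,3-bis(trimethylsilyloxy)buta-1,3-diene (methyl 4-{[(1Z)-1,3-bis(trimethylsilyloxy)buta-1,3-dien-1-yl]oxy}-2-methoxy-6-methylbenzoate)
Conditions: Me3SiCl (1.5 equiv), then LiN(iPr)2 (1.1 equiv) added dropwise, THF, −78 °C; to 0 °C; hexane, filtration, used crude
Reagents that add atoms: chlorotrimethylsilane, C[Si](C)(C)Cl
Why: Kinetic γ-deprotonation of the 3-silyloxy enoate by lithium diisopropylamide gives the lithium dienolate, which is O-silylated by the chlorosilane already present (in situ quench); −78 °C and immediate trapping should keep the aryl ester dienolate from eliminating the aryloxide, and the small excess of base limits deprotonation at the ring A aryl methyl group.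

Step 7
Reactants: 10 acetyl chloride; 11 1,1-dichloroethene
Product: 13 4,4-dichlorobut-3-en-2-one, via 4,4,4-trichlorobutan-2-one 12 (not isolated)
Conditions: AlCl3 (1.1 equiv), CH2Cl2, 0 °C to rt; ice–HCl; steam distillation
Reagents that add atoms: none
Why: Friedel–Crafts-type acylation of the alkene: the acylium ion adds to the CH2 terminus, chloride caps the dichloro-stabilised cation to give the trichloro ketone, and β-elimination of HCl on steam distillation gives the conjugated dichloro enone.

Step 8
Reactants: 13 4,4-dichlorobut-3-en-2-one; 14 benzyl alcohol
Product: 15 4,4-bis(benzyloxy)but-3-en-2-one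
Conditions: 14 (2.05 equiv), NaH (2.05 equiv), THF, 0 °C; then 13, 0 °C to rt; filtration through basic alumina, used fresh
Reagents that add atoms: none
Why: Two successive addition–elimination (vinylic substitution) steps of sodium benzyloxide at the β-carbon of the β,β-dichloro enone, as in the known preparation of the dimethoxy analogue; the push–pull ketene acetal formed is a much weaker acceptor, which should hold two equivalents of alkoxide back from a third addition.

Step 9
Reactants: 9 (1Z)-1-[3-methoxy-4-(methoxycarbonyl)-5-methylphenoxy]-1,3-bis(trimethylsilyloxy)buta-1,3-diene; 15 4,4-bis(benzyloxy)but-3-en-2-one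
Product: 16 3-methoxy-4-(methoxycarbonyl)-5-methylphenyl 4-(benzyloxy)-2-hydroxy-6-methylbenzoate
Conditions: 15 (1.2 equiv), TiCl4 (1.1 equiv) added last, CH2Cl2, 4 Å MS, −78 °C, slowly to 0 °C; 1 M HCl
Reagents that add atoms: none
Why: TiCl4 binds the ketone oxygen of 15 and turns the ketene acetal carbon into a dibenzyloxy-stabilised allyl cation; the terminal CH2 of 9, the most nucleophilic carbon of the bis(silyl enol ether), adds there in a Mukaiyama–Michael step (ring B bond C3–C4), and the adduct expels benzyloxide to titanium, leaving a benzyl vinylogous ester. The remaining 1-silyloxy enoate of the ring A ester, nucleophilic at the carbon between the two carbonyls, then adds to the titanium-activated methyl ketone in an intramolecular Mukaiyama aldol, a 6-(enolendo)-exo-trig closure that forms bond C1–C6; the vinylogous ester is a push–pull alkene and can rotate into the geometry the closure needs. Loss of water from the tertiary aldol and enolisation of the ring ketone aromatise the ring. The closest known reaction type is the TiCl4-mediated formal (3+3) cyclocondensation of 1,3-bis(silyloxy)buta-1,3-dienes with 3-alkoxy and 3,3-dialkoxy enones to salicylates; untested here are the aryl ester on the diene and benzyl as the alkoxy group. No stereocentre is formed. The selectivity needed is regiochemical: the diene terminus must bond to the acetal carbon and the central carbon to the ketone, so that methyl ends ortho and benzyloxy para to the ester; this should follow from the conjugate position of 15 being the softer and, under TiCl4, the more cationic site, which leaves the ketone for the intramolecular step. The two oxygens of ring B emerge differentiated, the one from the acetoacetate as a free chelated phenol and the one from the ketene acetal as its benzyl ether.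

Step 10
Reactants: 16 3-methoxy-4-(methoxycarbonyl)-5-methylphenyl 4-(benzyloxy)-2-hydroxy-6-methylbenzoate
Product: 17 3-methoxy-4-(methoxycarbonyl)-5-methylphenyl 4-(benzyloxy)-2-methoxy-6-methylbenzoate
Conditions: MeI (3 equiv), K2CO3 (2 equiv), DMF (dry), rt to 40 °C
Reagents that add atoms: iodomethane, CI
Why: Williamson O-methylation of the chelated salicylate phenol; dry carbonate is not nucleophilic, and the A–B ester is a di-ortho-substituted benzoate whose carbonyl is shielded, so it should survive.

Step 11
Reactants: 17 3-methoxy-4-(methoxycarbonyl)-5-methylphenyl 4-(benzyloxy)-2-methoxy-6-methylbenzoate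
Product: 18 3-methoxy-4-(methoxycarbonyl)-5-methylphenyl 4-hydroxy-2-methoxy-6-methylbenzoate
Conditions: H2 (1 atm), 10% Pd/C, EtOAc–THF, rt
Reagents that add atoms: none
Why: Hydrogenolysis of the benzyl aryl ether under neutral, alcohol-free conditions, which leaves the aryl ester and the methyl ester intact.

Step 12
Reactants: 1 methyl orsellinate
Product: 19 methyl 2,4-bis(benzyloxy)-6-methylbenzoate
Conditions: BnBr (2.5 equiv), K2CO3 (3 equiv), DMF, 60 °C
Reagents that add atoms: benzyl bromide, BrCc1ccccc1
Why: Exhaustive Williamson benzylation; in DMF with heating the chelated 2-hydroxyl is alkylated as well as the 4-hydroxyl.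

Step 13
Reactants: 19 methyl 2,4-bis(benzyloxy)-6-methylbenzoate
Product: 20 2,4-bis(benzyloxy)-6-methylbenzoic acid
Conditions: KOH (10 equiv), DMSO–H2O (4:1), 90 °C; then 1 M HCl
Reagents that add atoms: potassium hydroxide, [K+].[OH-]
Why: Saponification of a di-ortho-substituted methyl benzoate, which needs poorly solvated hydroxide in aqueous DMSO at elevated temperature; benzyl ethers are stable to base.

Step 14
Reactants: 20 2,4-bis(benzyloxy)-6-methylbenzoic acid
Product: 21 2,4-bis(benzyloxy)-6-methylbenzoyl chloride
Conditions: (COCl)2 (1.5 equiv), DMF (cat.), CH2Cl2, 0 °C to rt; evaporation
Reagents that add atoms: oxalyl chloride, O=C(Cl)C(=O)Cl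
Why: Acid chloride formation through the chloroiminium species from DMF and oxalyl chloride; mild enough for benzyl ethers, with only gaseous by-products.

Step 15
Reactants: 18 3-methoxy-4-(methoxycarbonyl)-5-methylphenyl 4-hydroxy-2-methoxy-6-methylbenzoate; 21 2,4-bis(benzyloxy)-6-methylbenzoyl chloride
Product: 22 3-methoxy-4-{[3-methoxy-4-(methoxycarbonyl)-5-methylphenoxy]carbonyl}-5-methylphenyl 2,4-bis(benzyloxy)-6-methylbenzoate
Conditions: 21 (1.3 equiv), Et3N (2 equiv), DMAP (0.2 equiv), CH2Cl2, 0 °C to rt
Reagents that add atoms: none
Why: DMAP-catalysed acylation of a phenol by an acid chloride, the standard depside coupling; the phenol of 18 has two free ortho positions, and the existing A–B ester is a shielded di-ortho-substituted benzoate that should resist transesterification.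

Step 16
Reactants: 22 3-methoxy-4-{[3-methoxy-4-(methoxycarbonyl)-5-methylphenoxy]carbonyl}-5-methylphenyl 2,4-bis(benzyloxy)-6-methylbenzoate
Product: 23 3-methoxy-4-{[3-methoxy-4-(methoxycarbonyl)-5-methylphenoxy]carbonyl}-5-methylphenyl 2,4-dihydroxy-6-methylbenzoate (CNP0514431.0)
Conditions: H2 (1 atm), 10% Pd/C, EtOAc–THF, rt
Reagents that add atoms: none
Why: Double hydrogenolysis of the ring C benzyl ethers under neutral conditions frees both phenols without touching the two depside esters or the methyl ester.

## Compound list

1 | methyl orsellinate (methyl 2,4-dihydroxy-6-methylbenzoate) | COC(=O)c1c(C)cc(O)cc1O | starting material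
2 | methyl 4-(benzyloxy)-2-hydroxy-6-methylbenzoate | COC(=O)c1c(C)cc(OCc2ccccc2)cc1O | intermediate
3 | methyl 4-(benzyloxy)-2-methoxy-6-methylbenzoate | COC(=O)c1c(C)cc(OCc2ccccc2)cc1OC | intermediate
4 | methyl 4-hydroxy-2-methoxy-6-methylbenzoate | COC(=O)c1c(C)cc(O)cc1OC | intermediate
5 | 2,2,6-trimethyl-4H-1,3-dioxin-4-one | CC1=CC(=O)OC(C)(C)O1 | starting material
6 | acetylketene (not isolated) | CC(=O)C=C=O | intermediate
7 | 3-methoxy-4-(methoxycarbonyl)-5-methylphenyl 3-oxobutanoate | COC(=O)c1c(C)cc(OC(=O)CC(C)=O)cc1OC | intermediate
8 | 3-methoxy-4-(methoxycarbonyl)-5-methylphenyl 3-(trimethylsilyloxy)but-2-enoate (E/Z mixture) | COC(=O)c1c(C)cc(OC(=O)C=C(C)O[Si](C)(C)C)cc1OC | intermediate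
9 | (1Z)-1-[3-methoxy-4-(methoxycarbonyl)-5-methylphenoxy]-1,3-bis(trimethylsilyloxy)buta-1,3-diene | COC(=O)c1c(C)cc(O/C(O[Si](C)(C)C)=C/C(=C)O[Si](C)(C)C)cc1OC | intermediate
10 | acetyl chloride | CC(=O)Cl | starting material
11 | 1,1-dichloroethene | C=C(Cl)Cl | starting material
12 | 4,4,4-trichlorobutan-2-one (not isolated) | CC(=O)CC(Cl)(Cl)Cl | intermediate
13 | 4,4-dichlorobut-3-en-2-one | CC(=O)C=C(Cl)Cl | intermediate
14 | benzyl alcohol | OCc1ccccc1 | starting material
15 | 4,4-bis(benzyloxy)but-3-en-2-one | CC(=O)C=C(OCc1ccccc1)OCc1ccccc1 | intermediate
16 | 3-methoxy-4-(methoxycarbonyl)-5-methylphenyl 4-(benzyloxy)-2-hydroxy-6-methylbenzoate | COC(=O)c1c(C)cc(OC(=O)c2c(C)cc(OCc3ccccc3)cc2O)cc1OC | intermediate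
17 | 3-methoxy-4-(methoxycarbonyl)-5-methylphenyl 4-(benzyloxy)-2-methoxy-6-methylbenzoate | COC(=O)c1c(C)cc(OC(=O)c2c(C)cc(OCc3ccccc3)cc2OC)cc1OC | intermediate
18 | 3-methoxy-4-(methoxycarbonyl)-5-methylphenyl 4-hydroxy-2-methoxy-6-methylbenzoate | COC(=O)c1c(C)cc(OC(=O)c2c(C)cc(O)cc2OC)cc1OC | intermediate
19 | methyl 2,4-bis(benzyloxy)-6-methylbenzoate | COC(=O)c1c(C)cc(OCc2ccccc2)cc1OCc1ccccc1 | intermediate
20 | 2,4-bis(benzyloxy)-6-methylbenzoic acid | OC(=O)c1c(C)cc(OCc2ccccc2)cc1OCc1ccccc1 | intermediate
21 | 2,4-bis(benzyloxy)-6-methylbenzoyl chloride | ClC(=O)c1c(C)cc(OCc2ccccc2)cc1OCc1ccccc1 | intermediate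
22 | 3-methoxy-4-{[3-methoxy-4-(methoxycarbonyl)-5-methylphenoxy]carbonyl}-5-methylphenyl 2,4-bis(benzyloxy)-6-methylbenzoate | COC(=O)c1c(C)cc(OC(=O)c2c(C)cc(OC(=O)c3c(C)cc(OCc4ccccc4)cc3OCc3ccccc3)cc2OC)cc1OC | intermediate
23 | 3-methoxy-4-{[3-methoxy-4-(methoxycarbonyl)-5-methylphenoxy]carbonyl}-5-methylphenyl 2,4-dihydroxy-6-methylbenzoate (CNP0514431.0) | COC(=O)c1c(C)cc(OC(=O)c2c(C)cc(OC(=O)c3c(C)cc(O)cc3O)cc2OC)cc1OC | target

## Step count and risk

Total step count: 16. Longest linear sequence: 11 steps (steps 1, 2, 3, 4, 5, 6, 9, 10, 11, 15, 16); the enone branch (steps 7, 8) and the ring C branch (steps 12, 13, 14) are side branches.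

Least certain steps:

Step 9 (key step). Three processes could defeat it:
- reversed regiochemistry, through initial 1,2-addition of the diene terminus to the titanium-bound ketone, which would place methyl para and benzyloxy ortho to the ester;
- Lewis-acid-induced loss of a benzyl group, either from the dibenzyloxy cation or from the product ether on warming;
- protodesilylation of the diene back to the acetoacetate by adventitious HCl before any C–C bond forms.

The fallback gives up the annulation for the classical depside assembly. It sets out from 3 and 4 and comes back at 17. Ester 3 would be saponified (KOH, aqueous DMSO, 90 °C) to 4-(benzyloxy)-2-methoxy-6-methylbenzoic acid F1. This would be converted with oxalyl chloride and catalytic DMF into 4-(benzyloxy)-2-methoxy-6-methylbenzoyl chloride F2, and phenol 4 would be acylated with it (Et3N, DMAP, CH2Cl2) to give 17 directly, already methylated at O2.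

Step 6. Three processes are the likely failures: expulsion of the ring A aryloxide from the lithium dienolate (elimination to a vinylketene), competing deprotonation of the ring A aryl methyl group ortho to the methyl ester followed by C-silylation, and hydrolysis of the diene on handling. The fallback replaces enolate chemistry by soft enolisation in one flask. It sets out from 7 and comes back at 9. Acetoacetate 7 would be treated with Me3SiOTf (2.2 equiv) and Et3N in Et2O from 0 °C to rt, so that both carbonyl groups are silylated through oxygen activation and amine deprotonation without any lithium species. Steps 5 and 6 would be bypassed, and no compound outside the route is made on this way (F0). This second soft silylation is established for 1,3-diketones and is less general for β-keto esters, which is why it is held in reserve.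

Step 8. The substitution may overshoot to the ortho ester by a third alkoxide addition, stall at the mono-benzyloxy chloro enone, or the ketene acetal may hydrolyse to the acetoacetate on work-up. The fallback builds the ketene acetal first and acylates it. It sets out from 14 and 10 and comes back at 15. Commercial bromoacetaldehyde diethyl acetal would be transacetalised with 14 (TsOH cat., toluene, ethanol distilled off) to 2-bromo-1,1-bis(benzyloxy)ethane F3. Dehydrobromination with KOtBu in THF would give 1,1-bis(benzyloxy)ethene F4, and C-acylation of this ketene acetal with acetyl chloride 10 and 2,6-lutidine in Et2O at 0 °C would give 15.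

Step 15. Acyl transfer from the di-ortho-substituted acid chloride may be slow enough for the phenoxide of 18 to attack the A–B ester of a second molecule, scrambling the depside. The fallback avoids base and phenoxide altogether. It sets out from 20 and 18 and comes back at 22. Acid 20 would be treated with trifluoroacetic anhydride in toluene at rt to form 2,4-bis(benzyloxy)-6-methylbenzoic trifluoroacetic anhydride F5, which acylates the neutral phenol 18 under acidic conditions to give 22; step 14 is then not needed.

## Further compounds

F1 | step 9 | 4-(benzyloxy)-2-methoxy-6-methylbenzoic acid | OC(=O)c1c(C)cc(OCc2ccccc2)cc1OC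
F2 | step 9 | 4-(benzyloxy)-2-methoxy-6-methylbenzoyl chloride | ClC(=O)c1c(C)cc(OCc2ccccc2)cc1OC
F0 | step 6 | none | none
F3 | step 8 | 2-bromo-1,1-bis(benzyloxy)ethane | BrCC(OCc1ccccc1)OCc1ccccc1
F4 | step 8 | 1,1-bis(benzyloxy)ethene | C=C(OCc1ccccc1)OCc1ccccc1
F5 | step 15 | 2,4-bis(benzyloxy)-6-methylbenzoic trifluoroacetic anhydride | O=C(OC(=O)C(F)(F)F)c1c(C)cc(OCc2ccccc2)cc1OCc1ccccc1
A1 | alternative 1 | 4-O-triisopropylsilyl ether of the target on ring C | COC(=O)c1c(C)cc(OC(=O)c2c(C)cc(OC(=O)c3c(C)cc(O[Si](C(C)C)(C(C)C)C(C)C)cc3O)cc2OC)cc1OC
A2 | alternative 1 | 3-methoxy-4-{[3-methoxy-4-(methoxycarbonyl)-5-methylphenoxy]carbonyl}-5-methylphenyl (2E)-5-diazo-3-methyl-4-oxopent-2-enoate | COC(=O)c1c(C)cc(OC(=O)c2c(C)cc(OC(=O)/C=C(\C)C(=O)C=[N+]=[N-])cc2OC)cc1OC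
A3 | alternative 1 | (triisopropylsilyloxy)ethyne | C#CO[Si](C(C)C)(C(C)C)C(C)C
A4 | alternative 2 | methyl 4-hydroxy-2-methoxy-6-methylbenzoate (same as 4) | COC(=O)c1c(C)cc(O)cc1OC
A5 | alternative 2 | methyl 4-methoxy-6-methyl-2-oxo-2H-pyran-5-carboxylate | COC(=O)C1=C(C)OC(=O)C=C1OC
A6 | alternative 2 | 1,1-bis(trimethylsilyloxy)ethene | C=C(O[Si](C)(C)C)O[Si](C)(C)C
A7 | alternative 3 | 3-methoxy-4-(methoxycarbonyl)-5-methylphenyl 4-hydroxy-2-methoxy-6-methylbenzoate (same as 18) | COC(=O)c1c(C)cc(OC(=O)c2c(C)cc(O)cc2OC)cc1OC
A8 | alternative 3 | 3-methoxy-4-(methoxycarbonyl)-5-methylphenyl but-2-ynoate | COC(=O)c1c(C)cc(OC(=O)C#CC)cc1OC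
A9 | alternative 3 | 1,1-dimethoxy-3-(trimethylsilyloxy)buta-1,3-diene | COC(OC)=CC(=C)O[Si](C)(C)C
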